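**Retrosynthetic overview**

- The strategy rests on the side chain on C6 of the 7-methoxycoumarin, numbered C1' (benzylic carbinol), C2' (carbon carrying the 2-methylbutanoyloxy group) and C3' (tertiary carbinol). C3' bears two identical methyl groups and is not stereogenic, so it can be carried as a methyl ketone; C2' then becomes the α-carbon of an acetonyl ester and C1' the carbonyl carbon of an aldol.
- Key disconnection C1'–C2': an amino-acid-catalysed syn-aldol between 7-methoxycoumarin-6-carbaldehyde and the acetonyl ester of (R)-2-methylbutanoic acid. The nucleophile brings the ester in on O2' and leaves O1' free, so no hydroxyl has to be acylated.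
- After the aldol: silylation of O1', chemoselective methyl addition to the ketone to complete C3', and desilylation.
- The aldehyde comes from 6-bromo-7-methoxycoumarin by reductive carbonylation (the formyl carbon becomes C1'); the donor comes from chloroacetone by carboxylate alkylation.
- Ring order: the benzene ring is bought; the pyranone ring is closed first (olefination, then lactonisation at O1–C2); no further ring is formed.

Key step: step 4

Remark on the chemistry: the facial sense assigned to the D-configured catalyst is taken from the transition-state model of the hydroxyacetone series; it is to be confirmed by Mosher ester analysis of the aldol product, and the L-configured catalyst would be used should the sense prove opposite.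

**Route**

Step 1
Reactants: 1 5-bromo-2-hydroxy-4-methoxybenzaldehyde; 2 ethyl (triphenylphosphoranylidene)acetate
Product: 4 6-bromo-7-methoxycoumarin, via (E)-hydroxycinnamate ester 3 (not isolated)
Conditions: PhNEt2, reflux (about 215 °C)
Reagents that add atoms: none
Why: Wittig olefination of the aldehyde by the stabilised ylide gives the 2-hydroxycinnamate 3, whose alkene geometry equilibrates at the boiling point of N,N-diethylaniline so that the Z form lactonises onto the free phenol with loss of ethanol, closing the pyranone ring at O1–C2 with the ylide providing C2 and C3 (Wittig olefination–lactonisation synthesis of coumarins).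

Step 2
Reactants: 4 6-bromo-7-methoxycoumarin
Product: 5 7-methoxy-2-oxo-2H-chromene-6-carbaldehyde
Conditions: Pd(OAc)2 (cat.), 1,4-bis(diphenylphosphino)butane, N-formylsaccharin, Et3SiH, Na2CO3, DMF, 80 °C
Reagents that add atoms: N-formylsaccharin, O=CN1C(=O)c2ccccc2S1(=O)=O
Why: Palladium-catalysed reductive carbonylation (formylation) of the aryl bromide, in which carbon monoxide released from N-formylsaccharin by the carbonate base inserts into the aryl–palladium bond and Et3SiH supplies the hydride that releases the aldehyde, under conditions that should leave the lactone, the aryl methyl ether and the C3=C4 bond untouched.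

Step 3
Reactants: 6 chloroacetone; 7 (R)-2-methylbutanoic acid
Product: 9 2-oxopropyl (2R)-2-methylbutanoate, via iodoacetone 8 (not isolated)
Conditions: Cs2CO3, NaI (cat.), DMF, rt
Reagents that add atoms: none
Why: The caesium carboxylate displaces halide from the α-halo ketone (SN2 O-alkylation with in situ Finkelstein activation), so the ester C–O bond is made at the CH2 carbon and the (R) stereocentre next to the carboxyl group is neither activated nor enolised.

Step 4
Reactants: 5 7-methoxy-2-oxo-2H-chromene-6-carbaldehyde; 9 2-oxopropyl (2R)-2-methylbutanoate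
Product: 10 (1R,2S)-1-hydroxy-1-(7-methoxy-2-oxo-2H-chromen-6-yl)-3-oxobutan-2-yl (2R)-2-methylbutanoate
Conditions: O-tert-butyl-D-threonine (20 mol%), 9 (2.5 equiv, excess recovered), N-methylpyrrolidone, 0 to 4 °C; stopped before full conversion, cold neutral aqueous work-up, crude product used at once
Reagents that add atoms: none
Why: Proposed new method: the free NH2 group of the amino acid is expected to form an imine with the ketone carbonyl of 9 and to tautomerise towards the oxygen-substituted CH2, giving a Z-enamine (N and O cis, accessible because a primary amine leaves a small N–H on nitrogen) that attacks the formyl carbon of 5 while the catalyst CO2H activates and orients the aldehyde by hydrogen bonding in a chair-like array; hydrolysis of the resulting iminium then liberates 10 and the catalyst. The nearest established reaction type is the direct syn-aldol of hydroxyacetone, O-protected hydroxyacetones and dihydroxyacetone with aryl aldehydes under O-tert-butyl-threonine catalysis, and what is untested is a donor whose α-oxygen is acylated by a chiral α-branched acid. The step forms only the C1'–C2' bond and closes no ring. C2' (S) and C1' (R) are both fixed by the catalyst: the Z-enamine imposes the syn relationship and the D-configuration of the amino acid should expose the si face of the aldehyde, whereas the distant acyl stereocentre is not expected to bias the outcome. Three selectivities are required, namely enamine formation at the acyloxy carbon and not at the methyl group, syn over anti, and a single aldehyde face, and they should be secured in turn by the acidifying α-oxygen, by the primary amine and by the catalyst configuration, the non-enolisable aldehyde 5 ruling out self-aldol. Transfer of the acyl group to the catalyst nitrogen, retro-aldol and acyl shift from O2' to O1' are countered by the α-branching of the acyl group, low temperature, excess donor, interruption before full conversion and direct silylation of the crude product.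

Step 5
Reactants: 10 (1R,2S)-1-hydroxy-1-(7-methoxy-2-oxo-2H-chromen-6-yl)-3-oxobutan-2-yl (2R)-2-methylbutanoate (crude)
Product: 11 (1R,2S)-1-(7-methoxy-2-oxo-2H-chromen-6-yl)-3-oxo-1-[(triethylsilyl)oxy]butan-2-yl (2R)-2-methylbutanoate
Conditions: TESOTf, 2,6-lutidine, CH2Cl2, −78 °C
Reagents that add atoms: triethylsilyl trifluoromethanesulfonate, CC[Si](CC)(CC)OS(=O)(=O)C(F)(F)F
Why: A silyl triflate with a hindered pyridine base silylates the secondary benzylic hydroxyl rapidly at low temperature without enolising the ketone (silyl ether protection), and capping O1' shuts off both the retro-aldol pathway and the acyl shift from O2' to O1'.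

Step 6
Reactants: 11 (1R,2S)-1-(7-methoxy-2-oxo-2H-chromen-6-yl)-3-oxo-1-[(triethylsilyl)oxy]butan-2-yl (2R)-2-methylbutanoate
Product: 12 (1R,2S)-3-hydroxy-1-(7-methoxy-2-oxo-2H-chromen-6-yl)-3-methyl-1-[(triethylsilyl)oxy]butan-2-yl (2R)-2-methylbutanoate
Conditions: MeMgCl premixed with anhydrous CeCl3 (about 1.2 equiv), THF, −78 °C; AcOH quench at −78 °C
Reagents that add atoms: methylmagnesium chloride, C[Mg]Cl
Why: The weakly basic, strongly oxophilic organocerium reagent (Imamoto-type 1,2-addition) should add to the activated α-acyloxy ketone far faster than to the hindered ester or the coumarin lactone and should not enolise C2', no stereocentre arises because the two methyl groups on C3' are identical, and the cold acidic quench protonates the tertiary alkoxide before it can take the acyl group from O2'.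

Step 7
Reactants: 12 (1R,2S)-3-hydroxy-1-(7-methoxy-2-oxo-2H-chromen-6-yl)-3-methyl-1-[(triethylsilyl)oxy]butan-2-yl (2R)-2-methylbutanoate
Product: 13 (1R,2S)-1,3-dihydroxy-1-(7-methoxy-2-oxo-2H-chromen-6-yl)-3-methylbutan-2-yl (2R)-2-methylbutanoate (CNP0295788.2)
Conditions: HF·pyridine, extra pyridine, THF, 0 °C; pH 7 phosphate buffer work-up
Reagents that add atoms: none
Why: Fluoride-driven cleavage of the triethylsilyl ether under buffered, mildly acidic conditions (desilylation) frees O1' without any base in reaction or work-up, so the ester should stay on O2' while the lactone and the tertiary alcohol are not affected.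

**Compound list**

1 | 5-bromo-2-hydroxy-4-methoxybenzaldehyde | O=Cc1cc(Br)c(OC)cc1O | starting material
2 | ethyl (triphenylphosphoranylidene)acetate | CCOC(=O)C=P(c1ccccc1)(c1ccccc1)c1ccccc1 | starting material
3 | ethyl (E)-3-(5-bromo-2-hydroxy-4-methoxyphenyl)prop-2-enoate | CCOC(=O)/C=C/c1cc(Br)c(OC)cc1O | intermediate
4 | 6-bromo-7-methoxycoumarin (6-bromo-7-methoxy-2H-chromen-2-one) | COc1cc2oc(=O)ccc2cc1Br | intermediate
5 | 7-methoxy-2-oxo-2H-chromene-6-carbaldehyde | COc1cc2oc(=O)ccc2cc1C=O | intermediate
6 | chloroacetone | CC(=O)CCl | starting material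
7 | (R)-2-methylbutanoic acid | CC[C@@H](C)C(=O)O | starting material
8 | iodoacetone | CC(=O)CI | intermediate
9 | 2-oxopropyl (2R)-2-methylbutanoate | CC[C@@H](C)C(=O)OCC(C)=O | intermediate
10 | (1R,2S)-1-hydroxy-1-(7-methoxy-2-oxo-2H-chromen-6-yl)-3-oxobutan-2-yl (2R)-2-methylbutanoate | CC[C@@H](C)C(=O)O[C@@H]([C@H](O)c1cc2ccc(=O)oc2cc1OC)C(C)=O | intermediate
11 | (1R,2S)-1-(7-methoxy-2-oxo-2H-chromen-6-yl)-3-oxo-1-[(triethylsilyl)oxy]butan-2-yl (2R)-2-methylbutanoate | CC[C@@H](C)C(=O)O[C@@H]([C@H](O[Si](CC)(CC)CC)c1cc2ccc(=O)oc2cc1OC)C(C)=O | intermediate
12 | (1R,2S)-3-hydroxy-1-(7-methoxy-2-oxo-2H-chromen-6-yl)-3-methyl-1-[(triethylsilyl)oxy]butan-2-yl (2R)-2-methylbutanoate | CC[C@@H](C)C(=O)O[C@@H]([C@H](O[Si](CC)(CC)CC)c1cc2ccc(=O)oc2cc1OC)C(C)(C)O | intermediate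
13 | (1R,2S)-1,3-dihydroxy-1-(7-methoxy-2-oxo-2H-chromen-6-yl)-3-methylbutan-2-yl (2R)-2-methylbutanoate (CNP0295788.2) | CC[C@@H](C)C(=O)O[C@@H]([C@H](O)c1cc2ccc(=O)oc2cc1OC)C(C)(C)O | target

**Step count and risks**

Total step count: 7. Longest linear sequence: 6 steps (steps 1, 2, 4, 5, 6, 7); the donor branch (step 3) joins at step 4.

Steps most likely to fail:

1. Step 4 (proposed new method). What may go wrong: transfer of the acyl group from the activated acetonyl ester to the catalyst nitrogen with loss of catalyst, sluggish addition to a moderately electron-rich aldehyde, erosion of the syn or facial selectivity, or retro-aldol and acyl shift while the reaction is running. Fallback by known chemistry, setting out from 5 and returning at 11: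
   - The same amino-acid-catalysed syn-aldol is run with a donor of the established ether-protected class, bought 1-(4-methoxybenzyloxy)propan-2-one (O-tert-butyl-D-threonine, N-methylpyrrolidone, 4 °C). It should give (3S,4R)-4-hydroxy-3-[(4-methoxybenzyl)oxy]-4-(7-methoxy-2-oxo-2H-chromen-6-yl)butan-2-one F1.
   - Silylation (TESOTf, 2,6-lutidine, CH2Cl2, −78 °C) should give (3S,4R)-3-[(4-methoxybenzyl)oxy]-4-(7-methoxy-2-oxo-2H-chromen-6-yl)-4-[(triethylsilyl)oxy]butan-2-one F2.
   - Oxidative removal of the 4-methoxybenzyl group (DDQ, CH2Cl2/pH 7 buffer, 0 °C) should give (3S,4R)-3-hydroxy-4-(7-methoxy-2-oxo-2H-chromen-6-yl)-4-[(triethylsilyl)oxy]butan-2-one F3.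
   - Steglich esterification of the only free hydroxyl with 7 (DCC, catalytic DMAP, CH2Cl2, 0 °C) should give 11, from which steps 6 and 7 follow unchanged.

2. Step 6. What may go wrong: competing attack of the methyl nucleophile on the ester or lactone carbonyl, base-induced epimerisation at C2', or transfer of the acyl group from O2' to the newly formed tertiary alkoxide. Fallback, setting out from 11 and returning at 12:
   - The ketone is methylenated under non-basic conditions (Zn, CH2Br2, TiCl4, THF/CH2Cl2, 0 °C to rt; Takai–Lombardo methylenation). This should give (1R,2R)-1-(7-methoxy-2-oxo-2H-chromen-6-yl)-3-methyl-1-[(triethylsilyl)oxy]but-3-en-2-yl (2R)-2-methylbutanoate F4; the spatial arrangement is unchanged and only the descriptor at C2' changes.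
   - Mukaiyama hydration (cobalt bis(acetylacetonate) Co(acac)2, PhSiH3, O2, i-PrOH, rt, reductive work-up) should add water in the Markovnikov sense through a tertiary radical and give 12 without an alkoxide ever being formed. The 1,1-disubstituted alkene is expected to react ahead of the conjugated C3=C4 bond of the coumarin.

3. Step 2. What may go wrong: hydride transfer to the arylpalladium intermediate before carbon monoxide insertion (hydrodebromination), or reduction of the coumarin C3=C4 bond by the silane. Fallback, setting out from 4 and returning at 5:
   - Suzuki–Miyaura vinylation with potassium vinyltrifluoroborate (PdCl2[1,1'-bis(diphenylphosphino)ferrocene], Et3N, n-PrOH, reflux) should give 7-methoxy-6-vinylcoumarin F5.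
   - Lemieux–Johnson cleavage of the electron-rich terminal vinyl group (OsO4 cat., NaIO4, 2,6-lutidine, dioxane/water, rt) should then give 5.

**Further compounds**

F1 | step 4 | (3S,4R)-4-hydroxy-3-[(4-methoxybenzyl)oxy]-4-(7-methoxy-2-oxo-2H-chromen-6-yl)butan-2-one | COc1ccc(CO[C@@H]([C@H](O)c2cc3ccc(=O)oc3cc2OC)C(C)=O)cc1
F2 | step 4 | (3S,4R)-3-[(4-methoxybenzyl)oxy]-4-(7-methoxy-2-oxo-2H-chromen-6-yl)-4-[(triethylsilyl)oxy]butan-2-one | COc1ccc(CO[C@@H]([C@H](O[Si](CC)(CC)CC)c2cc3ccc(=O)oc3cc2OC)C(C)=O)cc1
F3 | step 4 | (3S,4R)-3-hydroxy-4-(7-methoxy-2-oxo-2H-chromen-6-yl)-4-[(triethylsilyl)oxy]butan-2-one | O[C@@H]([C@H](O[Si](CC)(CC)CC)c1cc2ccc(=O)oc2cc1OC)C(C)=O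
F4 | step 6 | (1R,2R)-1-(7-methoxy-2-oxo-2H-chromen-6-yl)-3-methyl-1-[(triethylsilyl)oxy]but-3-en-2-yl (2R)-2-methylbutanoate | CC[C@@H](C)C(=O)O[C@@H]([C@H](O[Si](CC)(CC)CC)c1cc2ccc(=O)oc2cc1OC)C(C)=C
F5 | step 2 | 7-methoxy-6-vinylcoumarin | C=Cc1cc2ccc(=O)oc2cc1OC
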